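Assumption: the SMILES is read as (1E,3S,4Z,6S,7S,8R,10R) in germacrane numbering. The carbocycle is C1–C10, the lactone ring is O–C6–C7–C11–C12 with exocyclic C13, C14 sits on C10 and C15 on C4. This numbering is kept for all intermediates.

## The problem

- The target is a ten-membered carbocycle (C1–C10) trans-fused along C6–C7 to an α-methylene-γ-butyrolactone (O, C6, C7, C11, C12, exocyclic C13). The ring holds an E-alkene (C1=C2) and a Z-trisubstituted alkene (C4=C5) separated only by C3.
- Closing such a ring works against transannular strain and entropy. Neither alkene geometry can be corrected once the ring exists.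
- C6, C7 and C8 form a contiguous triad: a trans-lactone, with O6, C11 and O8 all syn along the chain C5–C9. Within it, C6 can control C7 and C8.
- C10 (tertiary carbinol, 1,3-anti to O8) and C3 (cis to O6 across the Z-alkene) are insulated from the triad by a CH2 group or by sp2 carbons. Each needs its own source of control.
- The fragile groups are:
  - the α-methylene lactone, a Michael acceptor;
  - the angelate, which isomerises Z to E with nucleophilic catalysts;
  - the doubly allylic C3 acetate and the tertiary allylic C10 alcohol, which both ionise easily.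
- O6 and O8 flank C7 symmetrically, so the lactone can migrate from O6 to O8 when O8 is free.
- The enabling feature is C3, the only ring atom bonded to two ring alkenes. At the ketone level C1=C2–C3(=O)–C4=C5 is a cross-conjugated dienone. Its carbonyl carbon can be delivered as carbon monoxide 20 between an alkenyl iodide at C4 and an alkenylstannane at C2.
- A second feature serves the triad. The lactone ring with its C11=C13 methylene and the C7–C8 bond is the SE2' adduct of a flat butenolide (C7=C11) that carries a metal on C13.

## Retrosynthesis

**C3 ester and C3 carbinol (25 ⇒ 24 ⇒ 23 ⇒ 22).**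
- Cut: no ring bond. The O3–acetyl bond is removed (24), C3 is raised to the ketone (23), and O10 is capped as a triethylsilyl ether (22).
- Against the alternative: carrying the acetate through the route is worse, because a doubly allylic acetate ionises with acid and with zerovalent palladium. The dienone is inert to both.
- Simplification: one stereocentre disappears and C1–C5 becomes planar.
- Forward demand: hydride must reach one face of C3 only, in 1,2 fashion, and a secondary hydroxyl must be acetylated beside a tertiary one.

**Both bonds to C3 (22 ⇒ 19 + 20).**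
- Cut: C2–C3 and C3–C4 together, so that C3 leaves as carbon monoxide 20. This gives the open-chain lactone 19, with an alkenyl iodide at C4 and an alkenylstannane at C2.
- Against the neighbours:
  - cutting only one of these bonds keeps C3 as an enal carbon and creates its stereocentre during ring closure;
  - cutting C1=C2 or C4=C5 leaves an alkene geometry to the ring closure.
- Simplification: 19 has one ring, one carbon and one stereocentre fewer than 24, and both geometries come from small fragments.
- Forward demand: 20 must insert faster than direct coupling occurs, both geometries must be retained, and ring closure must be preferred over chain growth.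

**O8–acyl bond (19 ⇒ 16 + 17).**
- Cut: the angelate is removed as angelic acid 17, leaving alcohol 16.
- Timing: the ester cannot come earlier, because O8 is only created with the C7–C8 bond. It should not come later, because a free O8 next to C12 invites lactone migration and could trap an acylpalladium species.
- Forward demand: acylation without Z-to-E isomerisation.

**C7–C8 (16 ⇒ 8 + 14).**
- Cut: C7–C8, with the C11=C13 double bond moved back to C7=C11. This gives the α-(bromomethyl)butenolide 8 and the aldehyde 14.
- Against the neighbour: cutting C6–C7 would need an open-chain 2-(halomethyl)enoate. Its alkene geometry and its facial bias would both have to be secured, and C8 would need a separate asymmetric step.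
- Advantage here: the ring of 8 locks the allyl geometry and its single stereocentre C6 shields one face.
- Simplification: each precursor has one stereocentre.
- Forward demand: attack through C7, anti to the C6 substituent, in a closed transition state.

**Butenolide (8 ⇒ 7 ⇒ 5 + 6; 5 ⇒ 4 ⇒ 3 ⇒ 1).**
- Cut: C7=C11 by metathesis logic (7), and O6–C12 as an ester bond to dienol 5 and 2-(bromomethyl)acrylic acid 6.
- Advantage: 6 brings C11, C12 and C13 with the bromide already in place, which avoids halogenation next to an iodoalkene.
- Further cuts: 5 comes from enal 4 by cutting C6–C7. Compound 4 comes from alcohol 3 and but-2-yn-1-ol 1.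
- Forward demand: one catalytic asymmetric vinyl transfer and a stereospecific hydroalumination–iodination.

**Aldehyde (14 ⇒ 13 ⇒ 12 ⇒ 11 ⇒ 10 ⇒ 9).**
- Cut: no C–C bond. The six carbons C8, C9, C10, C14, C1 and C2 are bought together as the enynol 9.
- C10 arises from asymmetric epoxidation (10) and reductive opening at C9 (11).
- The E-stannane arises from the alkyne (12 ⇒ 13) before any iodide is present.
- C8 is unmasked last (14).

## Roads not taken

**Alternative 1:** cut C6–C7 and O6–C12. This is the most obvious plan.
- Forward key step: intramolecular Nozaki–Hiyama or Barbier allylation of the Z-enal bromide A1, followed by lactonisation.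
- A1 must already carry C3, C8 and C10, each set by a separate operation in an open chain, so nothing is relayed.
- Its C3 acetate is γ to the aldehyde through C4=C5. That is a vinylogous α-acyloxy carbonyl, which divalent chromium or zinc can cleave reductively.
- Its Z-enal can isomerise before closure.
- The closing event would have to set C6 and C7 correctly relative to C8 from a flexible chain. The chosen plan sets C7 and C8 on a rigid five-membered ring.

**Alternative 2:** cut C1=C2.
- Forward key step: ring-closing metathesis of the tetraene A2.
- Both reacting vinyl groups are hindered, one by the quaternary C10 and the other by the C3 acetate.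
- A ten-membered ring gives no thermodynamic reason for the E-isomer, and strain favours reopening or dimerisation.
- The catalyst also meets the C11=C13 methylene.
- The chosen plan buys both geometries by stereospecific additions to alkynes and only transfers them.

**Alternative 3:** cut C3–C4 only.
- Forward key step: Nozaki–Hiyama–Kishi closure of the iodo-enal A3.
- This is the closest competitor.
- Ring closure and the C3 stereocentre are made in the same event, so they are controlled only by the conformation of the closing chain.
- The enal has to be installed on a late, crowded intermediate.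
- A large excess of CrCl2 at high dilution is needed.
- The chosen plan separates ring closure from the C3 problem, which is solved afterwards by reagent control on a rigid ring. The precursor is one carbon shorter.

Key step: step 13

## Steps

Step 1
Reactants: 1 but-2-yn-1-ol
Product: 3 (Z)-3-iodobut-2-en-1-ol, via cyclic alkenylalanate 2 (not isolated)
Conditions: NaAlH2(OCH2CH2OMe)2, THF, 0 °C to rt; then I2, −78 °C to 0 °C
Reagents that add atoms: iodine, [I][I]
Why: Hydroxyl-directed trans-hydroalumination of the propargylic alcohol places aluminium on C4 inside the five-membered ring of 2, and iodinolysis with retention gives the Z-alkenyl iodide; this fixes the C4=C5 geometry at the outset.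

Step 2
Reactants: 3 (Z)-3-iodobut-2-en-1-ol
Product: 4 (Z)-3-iodobut-2-enal
Conditions: MnO2, CH2Cl2, rt
Reagents that add atoms: none
Why: Allylic oxidation with MnO2 is neutral and stops at the aldehyde, so the Z-β-iodoenal should not isomerise; it is used without storage.

Step 3
Reactants: 4 (Z)-3-iodobut-2-enal
Product: 5 (3R,4Z)-5-iodohexa-1,4-dien-3-ol
Conditions: Zn(CH=CH2)2, (+)-MIB (10 mol %), toluene/hexane, −30 °C to 0 °C
Reagents that add atoms: divinylzinc, C=C[Zn]C=C
Why: Amino-alcohol-catalysed asymmetric alkenylzinc addition to an enal; (+)-MIB directs vinyl transfer to the Re face and sets C6 (R here because iodine raises the rank of C5, same spatial sense as 6S in 25). The bridged zinc alkoxide transition state favours 1,2-addition over addition–elimination at the iodo-bearing carbon.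

Step 4
Reactants: 5 (3R,4Z)-5-iodohexa-1,4-dien-3-ol; 6 2-(bromomethyl)prop-2-enoic acid
Product: 7 (3R,4Z)-5-iodohexa-1,4-dien-3-yl 2-(bromomethyl)prop-2-enoate
Conditions: DCC, DMAP (5 mol %), CH2Cl2, 0 °C
Reagents that add atoms: none
Why: Steglich esterification at O6; low temperature and only catalytic DMAP keep the allylic bromide from quaternisation, and C6 is not touched.

Step 5
Reactants: 7 (3R,4Z)-5-iodohexa-1,4-dien-3-yl 2-(bromomethyl)prop-2-enoate
Product: 8 (5R)-3-(bromomethyl)-5-[(1Z)-2-iodoprop-1-enyl]furan-2(5H)-one
Conditions: second-generation Grubbs catalyst RuCl2(=CHPh)(PCy3)(SIMes) (5 mol %), 1,4-benzoquinone (10 mol %), CH2Cl2, reflux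
Reagents that add atoms: none
Why: Ring-closing metathesis of an allylic 2-substituted acrylate to an α-substituted butenolide forms C7=C11 in a five-membered ring; the vinyl group initiates and the iodo-substituted trisubstituted alkene is inert. Benzoquinone suppresses ruthenium hydride isomerisation at the doubly allylic C6.

Step 6
Reactants: 9 (E)-3-methylpent-2-en-4-yn-1-ol
Product: 10 [(2S,3S)-3-ethynyl-3-methyloxiran-2-yl]methanol
Conditions: Ti(OiPr)4 (10 mol %), L-(+)-diethyl tartrate (12 mol %), t-BuOOH, 4 Å molecular sieves, CH2Cl2, −20 °C
Reagents that add atoms: tert-butyl hydroperoxide, CC(C)(C)OO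
Why: Sharpless asymmetric epoxidation; with the L-(+)-tartrate an E-allylic alcohol gives the (2S,3S)-epoxide, which fixes the C10–O bond in the sense needed for 10R.

Step 7
Reactants: 10 [(2S,3S)-3-ethynyl-3-methyloxiran-2-yl]methanol
Product: 11 (3R)-3-methylpent-4-yne-1,3-diol
Conditions: NaAlH2(OCH2CH2OMe)2, THF, −20 °C to 0 °C; aqueous Rochelle salt
Reagents that add atoms: none
Why: Regioselective reduction of a 2,3-epoxy alcohol to the 1,3-diol: hydride is delivered from the O8-bound aluminate to C9, so the tertiary C10–O bond and its configuration are kept. The terminal alkyne is deprotonated, and the alkynylaluminate should resist hydroalumination at or below 0 °C.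

Step 8
Reactants: 11 (3R)-3-methylpent-4-yne-1,3-diol
Product: 12 (3R)-3-methyl-1,3-bis(triethylsilyloxy)pent-4-yne
Conditions: Et3SiOTf (2.3 equiv), 2,6-lutidine, CH2Cl2, −78 °C to 0 °C
Reagents that add atoms: triethylsilyl trifluoromethanesulfonate, CC[Si](CC)(CC)OS(=O)(=O)C(F)(F)F
Why: A silyl triflate with a hindered base silylates the primary and the tertiary hydroxyl; the tertiary ether guards C10–O against retro-aldol cleavage and β-elimination once C8 is an aldehyde.

Step 9
Reactants: 12 (3R)-3-methyl-1,3-bis(triethylsilyloxy)pent-4-yne
Product: 13 (3R,4E)-3-methyl-1,3-bis(triethylsilyloxy)-5-(tributylstannyl)pent-4-ene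
Conditions: Bu3SnH, PdCl2(PPh3)2 (2 mol %), THF, 0 °C to rt
Reagents that add atoms: tributyltin hydride, CCCC[SnH](CCCC)CCCC
Why: Palladium-catalysed syn-hydrostannation of a terminal alkyne; the fully substituted C10 steers tin to the terminal C2 and gives the E-alkenylstannane that fixes C1=C2. The step is placed before any alkenyl iodide is present.

Step 10
Reactants: 13 (3R,4E)-3-methyl-1,3-bis(triethylsilyloxy)-5-(tributylstannyl)pent-4-ene
Product: 14 (3R,4E)-3-methyl-3-(triethylsilyloxy)-5-(tributylstannyl)pent-4-enal
Conditions: (COCl)2, DMSO, CH2Cl2, −78 °C to −30 °C; Et3N, −78 °C to 0 °C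
Reagents that add atoms: none
Why: Under Swern conditions a primary triethylsilyl ether is cleaved by the chlorosulfonium salt and oxidised in the same flask, while the tertiary silyl ether and the alkenylstannane should survive (selective oxidation of primary silyl ethers).

Step 11
Reactants: 8 (5R)-3-(bromomethyl)-5-[(1Z)-2-iodoprop-1-enyl]furan-2(5H)-one; 14 (3R,4E)-3-methyl-3-(triethylsilyloxy)-5-(tributylstannyl)pent-4-enal
Product: 16 (4S,5R)-4-[(1R,3R,4E)-1-hydroxy-3-methyl-3-(triethylsilyloxy)-5-(tributylstannyl)pent-4-enyl]-5-[(1Z)-2-iodoprop-1-enyl]-3-methylideneoxolan-2-one, via allylchromium dichloride 15 (not isolated)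
Conditions: CrCl2 (4 equiv, nickel-free), THF, 0 °C to rt; water
Reagents that add atoms: none
Why: Nozaki–Hiyama allylation: CrCl2 turns the allylic bromide into 15, which reacts through C7 (SE2') in a closed chair transition state and moves the double bond to C11=C13. The aldehyde meets the flat butenolide anti to the C6 alkenyl group (sets C7, trans-lactone), and the ring-locked allyl geometry (C6 trans to C13) with an equatorial aldehyde chain gives the anti adduct (sets C8), so C6 controls two stereocentres in one event. Without a nickel salt the alkenyl iodide is inert to CrCl2, and the stannane and silyl ether are tolerated.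

Step 12
Reactants: 16 the alcohol of step 11; 17 angelic acid [(Z)-2-methylbut-2-enoic acid]
Product: 19 the O8-angelate of 16 (6R,7S,8R,10R; Z-alkenyl iodide at C4 and E-alkenylstannane at C2), via angelic 2,4,6-trichlorobenzoic anhydride 18 (not isolated)
Conditions: 17, 2,4,6-trichlorobenzoyl chloride, Et3N, toluene, rt; then 16, 75 °C
Reagents that add atoms: none
Why: Yamaguchi-type mixed-anhydride acylation without DMAP is the standard way to form angelates without Z-to-E isomerisation; O8 is the only free hydroxyl, and capping it also stops lactone migration.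

Step 13
Reactants: 19 the iodide–stannane of step 12; 20 carbon monoxide
Product: 22 (1E,4Z,6S,7S,8R,10R)-8-angeloyloxy-3-oxo-10-(triethylsilyloxy)germacra-1,4,11(13)-trien-6,12-olide, via acylpalladium iodide 21 (not isolated)
Conditions: Pd2(dba)3 (10 mol %), AsPh3 (40 mol %), 20 (3 atm), THF/NMP, 45 °C, slow addition of 19 to about 1 mM
Reagents that add atoms: none
Why: Zerovalent palladium inserts into the C4–I bond with retention, 20 inserts to give 21, the E-alkenylstannane transfers C2 to palladium with retention, and reductive elimination forms C2–C3. The closest known reaction type is the carbonylative Stille macrocyclisation of an alkenyl halide or triflate with an alkenylstannane to a macrocyclic cross-conjugated dienone. The only ring closed is the ten-membered carbocycle; it closes end to end by reductive elimination from an eleven-membered palladacycle, and both new bonds end at the incoming carbonyl carbon. No stereocentre is created and C6, C7, C8 and C10 are spectators; what is transferred is the geometry of both alkenes, fixed in steps 1 and 9. Insertion of 20 must outrun direct coupling: direct coupling would need a nine-membered E,Z-diene ring, more strained than the ten-membered dienone, and pressure of 20 with the weakly donating AsPh3 favours the acyl complex. Ring closure must outrun chain growth: slow addition keeps 19 dilute, and the trans-lactone, the branched C7 and the quaternary C10 restrict the rotamers of both arms. Trapping of 21 by oxygen is excluded because O6 is tied up in the lactone (a free Z-γ-hydroxyl would give a butenolide), O8 is acylated and O10 is silylated. The α-methylene lactone, the angelate and the silyl ether should not react with the catalyst at this temperature.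

Step 14
Reactants: 22 the silyl ether of step 13
Product: 23 (1E,4Z,6S,7S,8R,10R)-8-angeloyloxy-10-hydroxy-3-oxogermacra-1,4,11(13)-trien-6,12-olide
Conditions: HF·pyridine, pyridine, THF, 0 °C to rt
Reagents that add atoms: none
Why: Buffered fluoride desilylation; it is done at the dienone stage, where no ionisable doubly allylic ester is present, and the E-geometry of C1=C2 keeps O10 from closing onto C3.

Step 15
Reactants: 23 the hydroxy dienone of step 14
Product: 24 (1E,3S,4Z,6S,7S,8R,10R)-8-angeloyloxy-3,10-dihydroxygermacra-1,4,11(13)-trien-6,12-olide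
Conditions: (R)-2-methyl-CBS-oxazaborolidine (0.5 equiv), catecholborane, toluene, −78 °C; MeOH, then aqueous buffer
Reagents that add atoms: none
Why: Corey–Bakshi–Shibata reduction gives 1,2-delivery of hydride; the α-methyl-branched C4 arm acts as the large and the unbranched C2 arm as the small substituent, so the (R)-catalyst should give 3S. Catecholborane at −78 °C should leave the α-methylene lactone and the esters alone.

Step 16
Reactants: 24 the diol of step 15
Product: 25 (1E,3S,4Z,6S,7S,8R,10R)-3-acetoxy-8-angeloyloxy-10-hydroxygermacra-1,4,11(13)-trien-6,12-olide (CNP0181631.2)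
Conditions: Ac2O (1.2 equiv), pyridine, DMAP (2 mol %), CH2Cl2, 0 °C
Reagents that add atoms: acetic anhydride, CC(=O)OC(C)=O
Why: Acetylation distinguishes the secondary C3 hydroxyl from the tertiary C10 hydroxyl on steric grounds; the mild base, low temperature and short time spare the angelate and the Michael acceptor.

## Compound list

1 | but-2-yn-1-ol | CC#CCO | starting material
2 | sodium cyclic alkenylalanate (five-membered O–Al–C4=C5–C6 ring, two 2-methoxyethoxy ligands) | CC1=CCO[Al-]1(OCCOC)OCCOC.[Na+] | intermediate
3 | (Z)-3-iodobut-2-en-1-ol | C/C(I)=C/CO | intermediate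
4 | (Z)-3-iodobut-2-enal | C/C(I)=C/C=O | intermediate
5 | (3R,4Z)-5-iodohexa-1,4-dien-3-ol | C=C[C@@H](O)/C=C(/C)I | intermediate
6 | 2-(bromomethyl)prop-2-enoic acid | C=C(CBr)C(=O)O | starting material
7 | (3R,4Z)-5-iodohexa-1,4-dien-3-yl 2-(bromomethyl)prop-2-enoate | C=C[C@@H](OC(=O)C(=C)CBr)/C=C(/C)I | intermediate
8 | (5R)-3-(bromomethyl)-5-[(1Z)-2-iodoprop-1-enyl]furan-2(5H)-one | BrCC1=C[C@H](/C=C(/C)I)OC1=O | intermediate
9 | (E)-3-methylpent-2-en-4-yn-1-ol | OC/C=C(/C#C)C | starting material
10 | [(2S,3S)-3-ethynyl-3-methyloxiran-2-yl]methanol | OC[C@@H]1O[C@@]1(C)C#C | intermediate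
11 | (3R)-3-methylpent-4-yne-1,3-diol | OCC[C@@](C)(O)C#C | intermediate
12 | (3R)-3-methyl-1,3-bis(triethylsilyloxy)pent-4-yne | CC[Si](CC)(CC)OCC[C@@](C)(O[Si](CC)(CC)CC)C#C | intermediate
13 | (3R,4E)-3-methyl-1,3-bis(triethylsilyloxy)-5-(tributylstannyl)pent-4-ene | CC[Si](CC)(CC)OCC[C@@](C)(O[Si](CC)(CC)CC)/C=C/[Sn](CCCC)(CCCC)CCCC | intermediate
14 | (3R,4E)-3-methyl-3-(triethylsilyloxy)-5-(tributylstannyl)pent-4-enal | O=CC[C@@](C)(O[Si](CC)(CC)CC)/C=C/[Sn](CCCC)(CCCC)CCCC | intermediate
15 | allylchromium dichloride derived from 8 (chromium on C13) | Cl[Cr](Cl)CC1=C[C@H](/C=C(/C)I)OC1=O | intermediate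
16 | (6R,7S,8R,10R)-8-hydroxy open-chain lactone (trans-lactone, Z-iodide at C4, E-stannane at C2, 10-OTES) | C=C1C(=O)O[C@@H](/C=C(/C)I)[C@@H]1[C@H](O)C[C@@](C)(O[Si](CC)(CC)CC)/C=C/[Sn](CCCC)(CCCC)CCCC | intermediate
17 | angelic acid, (Z)-2-methylbut-2-enoic acid | C/C=C(/C)C(=O)O | starting material
18 | angelic 2,4,6-trichlorobenzoic anhydride | C/C=C(/C)C(=O)OC(=O)c1c(Cl)cc(Cl)cc1Cl | intermediate
19 | (6R,7S,8R,10R)-8-angeloyloxy open-chain lactone (Z-iodide at C4, E-stannane at C2, 10-OTES) | C=C1C(=O)O[C@@H](/C=C(/C)I)[C@@H]1[C@H](OC(=O)/C(C)=C\C)C[C@@](C)(O[Si](CC)(CC)CC)/C=C/[Sn](CCCC)(CCCC)CCCC | intermediate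
20 | carbon monoxide | [C-]#[O+] | starting material
21 | acylpalladium iodide (C3 acyl on palladium, ligands omitted) | C=C1C(=O)O[C@@H](/C=C(/C)C(=O)[Pd]I)[C@@H]1[C@H](OC(=O)/C(C)=C\C)C[C@@](C)(O[Si](CC)(CC)CC)/C=C/[Sn](CCCC)(CCCC)CCCC | intermediate
22 | (1E,4Z,6S,7S,8R,10R)-8-angeloyloxy-3-oxo-10-(triethylsilyloxy)germacra-1,4,11(13)-trien-6,12-olide | C=C1C(=O)O[C@H]2/C=C(/C)C(=O)/C=C/[C@](C)(O[Si](CC)(CC)CC)C[C@@H](OC(=O)/C(C)=C\C)[C@H]12 | intermediate
23 | (1E,4Z,6S,7S,8R,10R)-8-angeloyloxy-10-hydroxy-3-oxogermacra-1,4,11(13)-trien-6,12-olide | C=C1C(=O)O[C@H]2/C=C(/C)C(=O)/C=C/[C@](C)(O)C[C@@H](OC(=O)/C(C)=C\C)[C@H]12 | intermediate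
24 | (1E,3S,4Z,6S,7S,8R,10R)-8-angeloyloxy-3,10-dihydroxygermacra-1,4,11(13)-trien-6,12-olide | C=C1C(=O)O[C@H]2/C=C(/C)[C@@H](O)/C=C/[C@](C)(O)C[C@@H](OC(=O)/C(C)=C\C)[C@H]12 | intermediate
25 | (1E,3S,4Z,6S,7S,8R,10R)-3-acetoxy-8-angeloyloxy-10-hydroxygermacra-1,4,11(13)-trien-6,12-olide | C=C1C(=O)O[C@H]2/C=C(/C)[C@@H](OC(C)=O)/C=C/[C@](C)(O)C[C@@H](OC(=O)/C(C)=C\C)[C@H]12 | target

## Step count and least certain steps

Total step count: 16. Longest linear sequence: 11 (steps 1–5 or steps 6–10, then steps 11–16).

**Step 13 (key step).**
- Most likely failure: chain growth by intermolecular transmetalation, because the effective molarity for a strained ten-membered ring is low.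
- Side processes: protodestannylation during the long addition, and slow ionisation of the allylic C6–O bond by zerovalent palladium.
- Fallback: it moves the ring closure to C3–C4 and uses an aldehyde carbon instead of 20. It sets out from 12.
  - Semi-hydrogenation over Pd/CaCO3 poisoned with Pb(OAc)2 and quinoline gives the vinyl carbinol bis(silyl ether) F1.
  - Swern oxidation gives the aldehyde F2.
  - Allylation with 8 and CrCl2 gives the alcohol F3.
  - Mixed-anhydride acylation with 17 gives the angelate F4.
  - HF·pyridine frees the tertiary alcohol F5.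
  - Cross-metathesis with crotonaldehyde, using the second-generation Hoveyda–Grubbs catalyst RuCl2(=CH-2-(iPrO)C6H4)(SIMes), gives the E-enal F6.
  - A Nozaki–Hiyama–Kishi closure (CrCl2, NiCl2 1 mol %, DMSO/THF, high dilution) joins C4 to C3.
- The fallback comes back to the route at 24.

**Step 11.**
- Most likely failure: reductive opening of the butenolide. In the 1,3-shifted form of the allylchromium species the metal sits on C7, β to the lactone oxygen on C6, and expulsion of the carboxylate would give a conjugated triene acid.
- Other risks: attack through C13 instead of C7, and migration of the lactone to the chromium alkoxide on O8.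
- Fallback: it replaces reductive umpolung by a preformed, non-reducing allylboron reagent. It sets out from 7.
  - Copper-catalysed borylation (B2pin2, CuCl, LiCl, KOAc, DMF, rt) gives the 2-(borylmethyl)acrylate F7.
  - Ring-closing metathesis as in step 5 gives the butenolide allylboronate F8.
  - Allylboration of 14 follows (toluene, 40 °C, or Sc(OTf)3 10 mol %, −40 °C), through the same chair and the same face.
- The fallback comes back to the route at 16.

**Step 15.**
- Most likely failure: poor facial selectivity. The two alkenyl arms differ only moderately in size, and the ring conformation may oppose the catalyst.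
- Side process: 1,4-reduction of an s-cis enone segment.
- Fallback: it takes the substrate-preferred face and corrects C3 by substitution. It sets out from 23.
  - Luche reduction (NaBH4, CeCl3·7H2O, MeOH, −78 °C) under ring control is taken to the 3-epimeric diol F9.
  - Mitsunobu inversion with acetic acid (PPh3, DIAD, toluene, 0 °C) installs the acetate with inversion. The tertiary hydroxyl does not react.
- The fallback comes back to the route at 25.

**Step 7.**
- Most likely failure: loss of the alkyne. This can happen by alkoxide-directed hydroalumination after the epoxide has opened, or by SN2' delivery of hydride to the alkynyl epoxide to give an allene.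
- Fallback: it removes the alkyne before any hydride is used. It sets out from 9.
  - Palladium-catalysed hydrostannation (Bu3SnH, PdCl2(PPh3)2) gives the stannyl dienol F10.
  - Sharpless epoxidation with L-(+)-diethyl tartrate at the allylic alcohol alkene gives the epoxy alcohol F11.
  - Directed reduction with NaAlH2(OCH2CH2OMe)2 gives the diol F12.
  - Double silylation as in step 8 follows.
- The fallback comes back to the route at 13.

## Further compounds

F1 | step 13 | (3R)-3-methyl-1,3-bis(triethylsilyloxy)pent-4-ene | CC[Si](CC)(CC)OCC[C@@](C)(O[Si](CC)(CC)CC)C=C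
F2 | step 13 | (3R)-3-methyl-3-(triethylsilyloxy)pent-4-enal | O=CC[C@@](C)(O[Si](CC)(CC)CC)C=C
F3 | step 13 | (6R,7S,8R,10R)-8-hydroxy open-chain lactone with vinyl group at C10 and 10-OTES | C=C1C(=O)O[C@@H](/C=C(/C)I)[C@@H]1[C@H](O)C[C@@](C)(O[Si](CC)(CC)CC)C=C
F4 | step 13 | O8-angelate of F3 | C=C1C(=O)O[C@@H](/C=C(/C)I)[C@@H]1[C@H](OC(=O)/C(C)=C\C)C[C@@](C)(O[Si](CC)(CC)CC)C=C
F5 | step 13 | 10-hydroxy compound from F4 | C=C1C(=O)O[C@@H](/C=C(/C)I)[C@@H]1[C@H](OC(=O)/C(C)=C\C)C[C@@](C)(O)C=C
F6 | step 13 | (1E)-enal with C3 as aldehyde carbon, Z-iodide at C4, free 10-OH | C=C1C(=O)O[C@@H](/C=C(/C)I)[C@@H]1[C@H](OC(=O)/C(C)=C\C)C[C@@](C)(O)/C=C/C=O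
F7 | step 11 | (3R,4Z)-5-iodohexa-1,4-dien-3-yl 2-[(pinacolatoboryl)methyl]prop-2-enoate | C=C[C@@H](OC(=O)C(=C)CB1OC(C)(C)C(C)(C)O1)/C=C(/C)I
F8 | step 11 | (5R)-5-[(1Z)-2-iodoprop-1-enyl]-3-[(pinacolatoboryl)methyl]furan-2(5H)-one | CC1(C)OB(CC2=C[C@H](/C=C(/C)I)OC2=O)OC1(C)C
F9 | step 15 | (3R)-epimer of 24 | C=C1C(=O)O[C@H]2/C=C(/C)[C@H](O)/C=C/[C@](C)(O)C[C@@H](OC(=O)/C(C)=C\C)[C@H]12
F10 | step 7 | (2E,4E)-3-methyl-5-(tributylstannyl)penta-2,4-dien-1-ol | OC/C=C(/C=C/[Sn](CCCC)(CCCC)CCCC)C
F11 | step 7 | {(2S,3S)-3-methyl-3-[(E)-2-(tributylstannyl)ethenyl]oxiran-2-yl}methanol | OC[C@@H]1O[C@@]1(C)/C=C/[Sn](CCCC)(CCCC)CCCC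
F12 | step 7 | (3R,4E)-3-methyl-5-(tributylstannyl)pent-4-ene-1,3-diol | OCC[C@@](C)(O)/C=C/[Sn](CCCC)(CCCC)CCCC
A1 | alternative 1 | open-chain (4Z)-enal (C6 aldehyde) with 3S-acetate, 8R-angelate, 10R-carbinol and methyl (Z)-2-(bromomethyl)enoate terminus at C7 | O=C/C=C(/C)[C@@H](OC(C)=O)/C=C/[C@](C)(O)C[C@@H](OC(=O)/C(C)=C\C)/C=C(\CBr)C(=O)OC
A2 | alternative 2 | lactone tetraene with vinyl groups on C3 and C10 | C=C1C(=O)O[C@@H](/C=C(/C)[C@@H](OC(C)=O)C=C)[C@@H]1[C@H](OC(=O)/C(C)=C\C)C[C@@](C)(O)C=C
A3 | alternative 3 | iodo-enal with 10-OTES (C3 aldehyde, Z-iodide at C4) | C=C1C(=O)O[C@@H](/C=C(/C)I)[C@@H]1[C@H](OC(=O)/C(C)=C\C)C[C@@](C)(O[Si](CC)(CC)CC)/C=C/C=O
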